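**Plan**
Numbering: ring A = C1–C5 + C10 (C4 = CMe2). Ring B = C5–C10 (C8 = CHMe, C9 = quaternary carbon). The chain is C11–C16, with C13 carrying CH2O and the furan on C16.
Cuts: O–S first. Then C4–C5 and C1–C10, which removes ring A and turns the ring-fusion carbon C10 into a ketone. Then C9–C11 and C8–CH3 together. In the chain, C13–C14.
Enabling feature: in ring B the diad C8 (CHMe)/C9 (C, Me, CH2) lies next to sp2 C10. With C10 read as C=O, C8–C9–C10 is the β-carbon, α-carbon and carbonyl of 2-methylcyclohex-2-enone, and C11–C12–C13 can be an allyl unit. One three-component operation (methyl nucleophile, enone, allylic bromide) then sets both ring stereocentres and attaches the whole furan-bearing chain.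
Forward: chain bromide by syn-carbocupration → three-component union on ring B → hydrogenation of C12=C13 → enol triflate, Negishi coupling and proton-induced closure of ring A (places C5=C10) → desilylation → sulfation.
Stereochemistry: C8 comes from the chiral copper catalyst. C9 comes from C8 (alkylation anti to the new methyl). C13 comes from a chiral iridium catalyst acting on a geometrically pure Z-alkene.

Key step: step 7

Assumption: for the two catalyst-controlled steps (7 and 8) the ligand antipode meant is the one that gives the drawn configuration; the sense of induction is to be confirmed on a model substrate.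
Assumption: the target is drawn and delivered as the free hydrogen sulfate; for storage it would be neutralised to its sodium salt.

Step 1
Reactants: 1 3-bromofuran; 2 oxetane
Product: 4 3-(furan-3-yl)propan-1-ol, via furan-3-yllithium 3 (not isolated)
Conditions: n-BuLi, THF, −78 °C; then 2, BF3·OEt2, −78 °C; H2O work-up
Reagents that add atoms: oxetane (2), C1COC1
Why: Bromine–lithium exchange at −78 °C gives 3 faster than it can isomerise to the 2-lithio species, and the aryllithium opens BF3-activated oxetane by SN2 attack at CH2 (Lewis-acid-promoted oxetane opening), which adds C14–C16 in one step.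

Step 2
Reactants: 4 3-(furan-3-yl)propan-1-ol
Product: 5 3-(3-bromopropyl)furan
Conditions: CBr4, PPh3, CH2Cl2, 0 °C
Reagents that add atoms: carbon tetrabromide, BrC(Br)(Br)Br
Why: Appel reaction of a primary alcohol under neutral conditions, which the acid-sensitive furan tolerates.

Step 3
Reactants: 6 tert-butyldimethyl(prop-2-yn-1-yloxy)silane; 7 ethyl chloroformate
Product: 9 ethyl 4-[(tert-butyldimethylsilyl)oxy]but-2-ynoate, via lithium acetylide 8 (not isolated)
Conditions: n-BuLi, THF, −78 °C; then 7, −78 → 0 °C
Reagents that add atoms: ethyl chloroformate (7), CCOC(=O)Cl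
Why: Deprotonation of the terminal alkyne and C-acylation of the lithium acetylide with a chloroformate is the standard route to 2-ynoates, and the silyl ether is inert to both reagents.

Step 4
Reactants: 5 3-(3-bromopropyl)furan; 9 ethyl 4-[(tert-butyldimethylsilyl)oxy]but-2-ynoate
Product: 13 ethyl (Z)-3-{[(tert-butyldimethylsilyl)oxy]methyl}-6-(furan-3-yl)hex-2-enoate, via Grignard reagent 10 (not isolated), via alkylcopper 11 (not isolated), via alkenylcopper adduct 12 (not isolated)
Conditions: 5, Mg, THF; CuBr·SMe2, THF/Me2S, −40 °C; 9, −78 °C; aq NH4Cl at −78 °C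
Reagents that add atoms: none
Why: Conjugate syn-carbocupration of a 2-ynoate puts the alkyl group on the β-carbon (C13) and copper on the α-carbon from the same face, and protonation of 12 at −78 °C with retention fixes the Z geometry (CH2OSi cis to the ester), the adduct being kept cold so that it does not equilibrate through the allenolate.

Step 5
Reactants: 13 the (Z)-enoate
Product: 14 (Z)-3-{[(tert-butyldimethylsilyl)oxy]methyl}-6-(furan-3-yl)hex-2-en-1-ol
Conditions: i-Bu2AlH (2.2 equiv), CH2Cl2, −78 °C; aq potassium sodium tartrate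
Reagents that add atoms: none
Why: 1,2-Reduction of an α,β-unsaturated ester with i-Bu2AlH stops at the allylic alcohol without touching alkene geometry, silyl ether or furan, and the neutral work-up avoids silyl migration between the two cis-disposed oxygens.

Step 6
Reactants: 14 the (Z)-allylic alcohol
Product: 15 3-[(4Z)-6-bromo-4-{[(tert-butyldimethylsilyl)oxy]methyl}hex-4-en-1-yl]furan
Conditions: CBr4, PPh3, CH2Cl2, −20 °C; used at once
Reagents that add atoms: carbon tetrabromide, BrC(Br)(Br)Br
Why: Appel bromination of a primary allylic alcohol at low temperature proceeds by SN2 displacement of the oxyphosphonium ion without allylic transposition or Z/E scrambling.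

Step 7
Reactants: 15 the (Z)-allylic bromide; 16 2-methylcyclohex-2-en-1-one; 17 methylmagnesium bromide
Product: 19 (2R,3S)-2-[(2Z)-3-{[(tert-butyldimethylsilyl)oxy]methyl}-6-(furan-3-yl)hex-2-en-1-yl]-2,3-dimethylcyclohexan-1-one, via magnesium enolate 18 (not isolated)
Conditions: 16 (1.5 equiv), Cu(OTf)2 (3 mol %), chiral hydroxyalkyl-imidazolinium hexafluorophosphate (carbene precursor, 4 mol %), 17 (1.4 equiv), Et2O, −30 °C; then 15 (1.0 equiv), DMPU, −30 °C → rt
Reagents that add atoms: methylmagnesium bromide (17), C[Mg]Br
Why: The carbene-bound methylcuprate formed from Cu(OTf)2, the imidazolinium salt and 17 binds the C=C of 16, adds at the β-carbon (C8) through a trivalent copper intermediate and eliminates reductively, which leaves the tetrasubstituted magnesium enolate 18 regiospecifically, and 18 then displaces bromide from 15 in an SN2 step that makes the C9–C11 bond and the quaternary centre. The closest known reaction type is the copper-catalysed asymmetric conjugate addition of Grignard reagents to 2-methylcycloalkenones with in-flask trapping of the magnesium enolate by allylic, benzylic or propargylic halides. No ring is closed in this step. C8 is set by the chiral carbene ligand, which shields one face of the bound enone, and C9 is set by C8: in the half-chair enolate the C8 methyl is pseudoaxial to escape A(1,2) strain with the C9 methyl, so the bromide approaches axially from the opposite face and ends trans to it, leaving the two methyl groups cis as in the target. The step needs C- over O-alkylation and C9 over C5 alkylation, secured by the soft allylic bromide, the regiodefined enolate and a temperature below that of enolate equilibration, and it needs SN2 over SN2' attack with retention of the Z geometry, secured by the fully substituted γ-carbon (C13) of 15. Reagent 17 is kept slightly below 16 in amount so that no methylcopper species is left to methylate 15.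

Step 8
Reactants: 19 the (Z)-alkenyl ketone
Product: 20 (2R,3S)-2-[(3R)-3-{[(tert-butyldimethylsilyl)oxy]methyl}-6-(furan-3-yl)hexyl]-2,3-dimethylcyclohexan-1-one
Conditions: [Ir(cod)(L*)]BArF (2 mol %; L* = chiral bicyclic pyridine–phosphinite N,P ligand; BArF = B[3,5-(CF3)2C6H3]4), H2 (50 bar), CH2Cl2, rt
Reagents that add atoms: none
Why: Iridium N,P-ligand catalysed asymmetric hydrogenation of a trisubstituted alkene places the only vinylic hydrogen (on C12) in the crowded quadrant of the catalyst, so the pure Z-alkene is hydrogenated on one face and C13 is set as R, while the hindered ketone and, at room temperature, the furan stay untouched.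

Step 9
Reactants: 20 the saturated ketone
Product: 22 (5S,6R)-6-[(3R)-3-{[(tert-butyldimethylsilyl)oxy]methyl}-6-(furan-3-yl)hexyl]-5,6-dimethylcyclohex-1-en-1-yl trifluoromethanesulfonate, via potassium enolate 21 (not isolated)
Conditions: KN(SiMe3)2, THF, −78 °C; PhNTf2, −78 → 0 °C
Reagents that add atoms: N-phenylbis(trifluoromethanesulfonimide), O=S(=O)(N(c1ccccc1)S(=O)(=O)C(F)(F)F)C(F)(F)F
Why: C9 is quaternary, so the base can only enolise towards C5, and O-sulfonylation of 21 gives a single enol triflate (kinetic enolate triflation).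

Step 10
Reactants: 22 the enol triflate; 23 5-bromo-2-methylpent-2-ene
Product: 26 tert-butyl{[(2R)-2-{2-[(1R,6S)-1,6-dimethyl-2-(4-methylpent-3-en-1-yl)cyclohex-2-en-1-yl]ethyl}-5-(furan-3-yl)pentyl]oxy}dimethylsilane, via homoprenylmagnesium bromide 24 (not isolated), via homoprenylzinc bromide 25 (not isolated)
Conditions: 23, Mg, THF; ZnBr2, 0 °C; then 22, Pd(dppf)Cl2 (5 mol %), THF, 50 °C
Reagents that add atoms: none
Why: Negishi coupling of an alkenyl triflate with a homoallylic alkylzinc halide forms the C10–C1 bond, the wide-bite-angle dppf ligand favouring reductive elimination over β-hydride elimination, and the zinc reagent leaves silyl ether and furan alone.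

Step 11
Reactants: 26 the 1,5-diene
Product: 27 tert-butyl{[(2R)-5-(furan-3-yl)-2-{2-[(1R,2S)-1,2,5,5-tetramethyl-1,2,3,4,5,6,7,8-octahydronaphthalen-1-yl]ethyl}pentyl]oxy}dimethylsilane
Conditions: SnCl4 (20 mol %), 2-methoxyphenol (20 mol %), CH2Cl2, −78 → −40 °C; Et3N quench at low temperature
Reagents that add atoms: none
Why: In this proton-initiated cation–olefin cyclisation, Markovnikov protonation of the prenyl-type alkene gives the C4 tertiary cation, C5 of the ring alkene attacks it in a 6-endo-trig closure that forms ring A, and loss of H5 from the C10 tertiary cation gives the tetrasubstituted C5=C10 alkene as the thermodynamic sink, so no new stereocentre remains and any silyl ether lost here converges in step 12.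

Step 12
Reactants: 27 the bicyclic silyl ether
Product: 28 (2R)-5-(furan-3-yl)-2-{2-[(1R,2S)-1,2,5,5-tetramethyl-1,2,3,4,5,6,7,8-octahydronaphthalen-1-yl]ethyl}pentan-1-ol
Conditions: Bu4NF, THF, 0 °C → rt
Reagents that add atoms: none
Why: Fluoride-induced cleavage of a primary silyl ether, driven by the Si–F bond, is mild enough for furan and alkene.

Step 13
Reactants: 28 the primary alcohol
Product: 29 (2R)-5-(furan-3-yl)-2-{2-[(1R,2S)-1,2,5,5-tetramethyl-1,2,3,4,5,6,7,8-octahydronaphthalen-1-yl]ethyl}pentyl hydrogen sulfate (target)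
Conditions: SO3·pyridine (3 equiv), DMF, 0 °C → rt; short passage over cold H+-form sulfonic acid resin
Reagents that add atoms: sulfur trioxide–pyridine complex, O=S(=O)([O-])[n+]1ccccc1
Why: O-Sulfation of a primary alcohol with SO3·pyridine is much faster at or below room temperature than C-sulfonation of the furan, and the cold acid resin exchanges pyridinium for a proton.

**Compound list**
1 | 3-bromofuran | Brc1ccoc1 | starting material
2 | oxetane | C1COC1 | starting material
3 | furan-3-yllithium | [Li]c1ccoc1 | intermediate
4 | 3-(furan-3-yl)propan-1-ol | OCCCc1ccoc1 | intermediate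
5 | 3-(3-bromopropyl)furan | BrCCCc1ccoc1 | intermediate
6 | tert-butyldimethyl(prop-2-yn-1-yloxy)silane | C#CCO[Si](C)(C)C(C)(C)C | starting material
7 | ethyl chloroformate | CCOC(=O)Cl | starting material
8 | lithium acetylide of 6 | [Li]C#CCO[Si](C)(C)C(C)(C)C | intermediate
9 | ethyl 4-[(tert-butyldimethylsilyl)oxy]but-2-ynoate | CCOC(=O)C#CCO[Si](C)(C)C(C)(C)C | intermediate
10 | 3-(furan-3-yl)propylmagnesium bromide | Br[Mg]CCCc1ccoc1 | intermediate
11 | 3-(furan-3-yl)propylcopper | [Cu]CCCc1ccoc1 | intermediate
12 | alkenylcopper adduct (Cu cis to the furylpropyl group) | CCOC(=O)/C([Cu])=C(CCCc1ccoc1)\CO[Si](C)(C)C(C)(C)C | intermediate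
13 | ethyl (Z)-3-{[(tert-butyldimethylsilyl)oxy]methyl}-6-(furan-3-yl)hex-2-enoate | CCOC(=O)/C=C(CCCc1ccoc1)\CO[Si](C)(C)C(C)(C)C | intermediate
14 | (Z)-3-{[(tert-butyldimethylsilyl)oxy]methyl}-6-(furan-3-yl)hex-2-en-1-ol | OC/C=C(CCCc1ccoc1)\CO[Si](C)(C)C(C)(C)C | intermediate
15 | 3-[(4Z)-6-bromo-4-{[(tert-butyldimethylsilyl)oxy]methyl}hex-4-en-1-yl]furan | BrC/C=C(CCCc1ccoc1)\CO[Si](C)(C)C(C)(C)C | intermediate
16 | 2-methylcyclohex-2-en-1-one | CC1=CCCCC1=O | starting material
17 | methylmagnesium bromide | C[Mg]Br | starting material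
18 | bromomagnesium (3S)-2,3-dimethylcyclohex-1-en-1-olate | C[C@H]1CCCC(O[Mg]Br)=C1C | intermediate
19 | (2R,3S)-2-[(2Z)-3-{[(tert-butyldimethylsilyl)oxy]methyl}-6-(furan-3-yl)hex-2-en-1-yl]-2,3-dimethylcyclohexan-1-one | C[C@H]1CCCC(=O)[C@]1(C)C/C=C(CCCc1ccoc1)\CO[Si](C)(C)C(C)(C)C | intermediate
20 | (2R,3S)-2-[(3R)-3-{[(tert-butyldimethylsilyl)oxy]methyl}-6-(furan-3-yl)hexyl]-2,3-dimethylcyclohexan-1-one | C[C@H]1CCCC(=O)[C@]1(C)CC[C@@H](CCCc1ccoc1)CO[Si](C)(C)C(C)(C)C | intermediate
21 | potassium enolate of 20 (C5=C10) | C[C@H]1CCC=C(O[K])[C@]1(C)CC[C@@H](CCCc1ccoc1)CO[Si](C)(C)C(C)(C)C | intermediate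
22 | (5S,6R)-6-[(3R)-3-{[(tert-butyldimethylsilyl)oxy]methyl}-6-(furan-3-yl)hexyl]-5,6-dimethylcyclohex-1-en-1-yl trifluoromethanesulfonate | C[C@H]1CCC=C(OS(=O)(=O)C(F)(F)F)[C@]1(C)CC[C@@H](CCCc1ccoc1)CO[Si](C)(C)C(C)(C)C | intermediate
23 | 5-bromo-2-methylpent-2-ene | CC(C)=CCCBr | starting material
24 | 4-methylpent-3-en-1-ylmagnesium bromide | CC(C)=CCC[Mg]Br | intermediate
25 | 4-methylpent-3-en-1-ylzinc bromide | CC(C)=CCC[Zn]Br | intermediate
26 | tert-butyl{[(2R)-2-{2-[(1R,6S)-1,6-dimethyl-2-(4-methylpent-3-en-1-yl)cyclohex-2-en-1-yl]ethyl}-5-(furan-3-yl)pentyl]oxy}dimethylsilane | C[C@H]1CCC=C(CCC=C(C)C)[C@]1(C)CC[C@@H](CCCc1ccoc1)CO[Si](C)(C)C(C)(C)C | intermediate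
27 | tert-butyl{[(2R)-5-(furan-3-yl)-2-{2-[(1R,2S)-1,2,5,5-tetramethyl-1,2,3,4,5,6,7,8-octahydronaphthalen-1-yl]ethyl}pentyl]oxy}dimethylsilane | C[C@H]1CCC2=C(CCCC2(C)C)[C@]1(C)CC[C@@H](CCCc1ccoc1)CO[Si](C)(C)C(C)(C)C | intermediate
28 | (2R)-5-(furan-3-yl)-2-{2-[(1R,2S)-1,2,5,5-tetramethyl-1,2,3,4,5,6,7,8-octahydronaphthalen-1-yl]ethyl}pentan-1-ol | C[C@H]1CCC2=C(CCCC2(C)C)[C@]1(C)CC[C@@H](CCCc1ccoc1)CO | intermediate
29 | (2R)-5-(furan-3-yl)-2-{2-[(1R,2S)-1,2,5,5-tetramethyl-1,2,3,4,5,6,7,8-octahydronaphthalen-1-yl]ethyl}pentyl hydrogen sulfate | C[C@H]1CCC2=C(CCCC2(C)C)[C@]1(C)CC[C@@H](CCCc1ccoc1)COS(=O)(=O)O | target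

Total step count: 13. Longest linear sequence: 12 (steps 1, 2, 4–13).

**Steps most likely to fail**

Step 7.
- What may go wrong: C-alkylation of the crowded tetrasubstituted magnesium enolate may be slow. Proton transfer to the less substituted enolate, O-alkylation or copper-mediated methylation of the bromide could then take over. Facial control in the methyl transfer may also be incomplete.
- Fallback: it sets out from 18 (made from 16 and 17 as in step 7) and from 14, and comes back at 19. The enolate is silylated with Me3SiCl to {[(3S)-2,3-dimethylcyclohex-1-en-1-yl]oxy}trimethylsilane F1, which can be purified and checked for enantiopurity. Alcohol 14 is acylated with methyl chloroformate/pyridine to the (Z)-allylic methyl carbonate F2. The two are joined by palladium-catalysed allylic alkylation (Tsuji–Trost type; Pd2(dba)3, dppe, Bu4N[Ph3SiF2] as substoichiometric initiator, THF, rt). Zerovalent palladium ionises F2 to a π-allyl complex, and the methoxide set free releases the enolate from F1 in low concentration under near-neutral conditions. Attack at the CH2 terminus of the allyl unit, anti to the C8 methyl, should give 19.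

Step 8.
- What may go wrong: facial selectivity may be poor, or the alkene may undergo Z/E isomerisation before hydrogen delivery. Turnover at the crowded alkene may be slow enough for furan reduction to set in.
- Fallback: it sets out from 13 and from the silyl enol ether F1 and comes back at 20, with C13 set before the union.
  - Copper hydride conjugate reduction of the β,β-disubstituted enoate 13 (Cu(OAc)2, DTBM-SEGPHOS, polymethylhydrosiloxane, t-BuOH, toluene, 0 °C) should give ethyl (3R)-3-{[(tert-butyldimethylsilyl)oxy]methyl}-6-(furan-3-yl)hexanoate F3.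
  - i-Bu2AlH gives (3R)-3-{[(tert-butyldimethylsilyl)oxy]methyl}-6-(furan-3-yl)hexan-1-ol F4.
  - PhSSPh/Bu3P gives the phenyl sulfide F5.
  - N-chlorosuccinimide gives the α-chloro sulfide F6.
  - ZnBr2-catalysed phenylthioalkylation of F1 with F6 uses a thionium ion as an SN1-active equivalent of the primary alkyl halide, and attack anti to the C8 methyl gives the α-(1-phenylthioalkyl) ketone F7.
  - Raney nickel deactivated in acetone removes the sulfur and gives 20.

Step 11.
- What may go wrong: the acid may destroy the furan by protonation and oligomerisation. Desilylation may occur early. A 1,2-shift from C9 to the C10 cation may occur before proton loss.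
- Fallback: it sets out from 26, comes back at 27 and makes no new compound. Ring A is closed without acid by a radical cycloisomerisation started by hydrogen-atom transfer (Co(salen)Cl, salen = N,N'-bis(3,5-di-tert-butylsalicylidene)ethane-1,2-diamine dianion, 5 mol %, PhSiH3 as substoichiometric activator, benzene, rt → 50 °C). A cobalt hydride gives H to C3 of the more accessible prenyl-type alkene. The C4 tertiary radical adds to the CH terminus C5 in the 6-endo mode, because the 5-exo mode would have to attack fully substituted C10 next to quaternary C9. Divalent cobalt then takes H back from the C10 radical. Reversible hydrogen-atom transfer should move the alkene to the tetrasubstituted C5=C10 position.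

**Further compounds**
F1 | step 7 | {[(3S)-2,3-dimethylcyclohex-1-en-1-yl]oxy}trimethylsilane | C[C@H]1CCCC(O[Si](C)(C)C)=C1C
F2 | step 7 | (2Z)-3-{[(tert-butyldimethylsilyl)oxy]methyl}-6-(furan-3-yl)hex-2-en-1-yl methyl carbonate | COC(=O)OC/C=C(CCCc1ccoc1)\CO[Si](C)(C)C(C)(C)C
F3 | step 8 | ethyl (3R)-3-{[(tert-butyldimethylsilyl)oxy]methyl}-6-(furan-3-yl)hexanoate | CCOC(=O)C[C@@H](CCCc1ccoc1)CO[Si](C)(C)C(C)(C)C
F4 | step 8 | (3R)-3-{[(tert-butyldimethylsilyl)oxy]methyl}-6-(furan-3-yl)hexan-1-ol | OCC[C@@H](CCCc1ccoc1)CO[Si](C)(C)C(C)(C)C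
F5 | step 8 | tert-butyl{[(2R)-5-(furan-3-yl)-2-[2-(phenylsulfanyl)ethyl]pentyl]oxy}dimethylsilane | c1ccccc1SCC[C@@H](CCCc1ccoc1)CO[Si](C)(C)C(C)(C)C
F6 | step 8 | tert-butyl{[(2R)-2-[2-chloro-2-(phenylsulfanyl)ethyl]-5-(furan-3-yl)pentyl]oxy}dimethylsilane (epimers at the CHCl carbon) | ClC(Sc1ccccc1)C[C@@H](CCCc1ccoc1)CO[Si](C)(C)C(C)(C)C
F7 | step 8 | (2R,3S)-2-[(3R)-3-{[(tert-butyldimethylsilyl)oxy]methyl}-6-(furan-3-yl)-1-(phenylsulfanyl)hexyl]-2,3-dimethylcyclohexan-1-one (epimers at the CHS carbon) | C[C@H]1CCCC(=O)[C@]1(C)C(Sc1ccccc1)C[C@@H](CCCc1ccoc1)CO[Si](C)(C)C(C)(C)C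
F0 | step 11 | none | none
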